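**Assumption:** the target is an achiral, planar isoflavone with no stereocentre, so no enantiocontrol is needed; the only stereo-element in the route is the (Z)-alkene of compound 9.

## Retrosynthetic overview

1. Target 16 ⇐ hydrogenolysis of the two benzyl ethers of 15; the 8-OH of 15 ⇐ late para-hydroxylation (Elbs) of the 5-hydroxy-isoflavone 13.
2. Isoflavone 12 ⇐ A-ring salicylaldehyde 5, used as an acyl anion through its carbene (Breslow) adduct (C4), plus B-ring (Z)-bromonitroalkene 9 (C3 and C2). The key C4–C3 bond joins two natively electrophilic carbons; O1–C2 closure and loss of HBr and HNO2 follow in the same pot.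
3. Aldehyde 5 ⇐ 2,4,6-trihydroxybenzaldehyde by dibenzylation, Elbs para-hydroxylation and O-methylation. This places the 6-OMe and fixes which OH becomes O1.
4. Bromonitroalkene 9 ⇐ 3-hydroxy-4,5-dimethoxybenzaldehyde by O-benzylation and condensation with bromonitromethane.
5. Ring order: both benzene rings are bought; the pyranone ring is the only ring formed, in the key step.

## Route

Step 1
Reactants: 1 2,4,6-trihydroxybenzaldehyde
Product: 2 2,4-bis(benzyloxy)-6-hydroxybenzaldehyde
Conditions: BnBr (2.1 equiv), K2CO3 (2.2 equiv), DMF, 0 °C to rt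
Reagents that add atoms: benzyl bromide, BrCc1ccccc1
Why: Chelation-controlled Williamson etherification: the 4-OH and one ortho-OH are alkylated, while the OH hydrogen-bonded to the formyl group stays free and later becomes O1.

Step 2
Reactants: 2 2,4-bis(benzyloxy)-6-hydroxybenzaldehyde
Product: 4 2,4-bis(benzyloxy)-3,6-dihydroxybenzaldehyde, via aryl sulfate 3 (not isolated)
Conditions: K2S2O8 (1.1 equiv), aq KOH, pyridine, 10–20 °C; then 2 M H2SO4, toluene, 80 °C
Reagents that add atoms: potassium peroxodisulfate, [K+].[K+].[O-]S(=O)(=O)OOS(=O)(=O)[O-]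
Why: Elbs persulfate oxidation: the phenoxide attacks the peroxide oxygen through its only para carbon (C3), and the aryl sulfate is then hydrolysed by acid, which benzyl ethers tolerate.

Step 3
Reactants: 4 2,4-bis(benzyloxy)-3,6-dihydroxybenzaldehyde
Product: 5 2,4-bis(benzyloxy)-6-hydroxy-3-methoxybenzaldehyde
Conditions: MeI (1.05 equiv), K2CO3 (1.1 equiv), acetone, rt, N2
Reagents that add atoms: iodomethane, CI
Why: Selective Williamson O-methylation of the non-chelated 3-OH; the 6-OH hydrogen-bonded to the aldehyde is far less nucleophilic.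

Step 4
Reactants: 6 3-hydroxy-4,5-dimethoxybenzaldehyde
Product: 7 3-(benzyloxy)-4,5-dimethoxybenzaldehyde
Conditions: BnBr (1.1 equiv), K2CO3, DMF, 60 °C
Reagents that add atoms: benzyl bromide, BrCc1ccccc1
Why: Williamson etherification masks the B-ring phenol, which would otherwise be the preferred site of the later persulfate oxidation.

Step 5
Reactants: 7 3-(benzyloxy)-4,5-dimethoxybenzaldehyde; 8 bromonitromethane
Product: 9 (Z)-1-(benzyloxy)-5-(2-bromo-2-nitroethenyl)-2,3-dimethoxybenzene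
Conditions: Me2NH·HCl, KF (cat.), m-xylene, 125 °C, Dean–Stark
Reagents that add atoms: none
Why: Henry (nitroaldol) condensation with dehydration under azeotropic water removal gives the thermodynamic (Z)-alkene, with the aryl group trans to NO2.

Step 6
Reactants: 5 2,4-bis(benzyloxy)-6-hydroxy-3-methoxybenzaldehyde; 9 (Z)-1-(benzyloxy)-5-(2-bromo-2-nitroethenyl)-2,3-dimethoxybenzene
Product: 12 5,7-bis(benzyloxy)-3-[3-(benzyloxy)-4,5-dimethoxyphenyl]-6-methoxy-4H-chromen-4-one, via bromonitro ketone 10 (not isolated), via 2-nitroisoflavanone 11 (not isolated)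
Conditions: 2-(pentafluorophenyl)-6,7-dihydro-5H-pyrrolo[2,1-c][1,2,4]triazolium BF4 (20 mol%), K2CO3 (2.5 equiv), 4 Å MS, THF/t-AmOH, 0 to 40 °C, slow addition of 9
Reagents that add atoms: none
Why: Proposed new method: the carbene adds to the hydrogen-bond-activated formyl group of 5 to give a Breslow intermediate (acyl anion equivalent), which undergoes Stetter conjugate addition to the aryl-bearing β-carbon of 9 and forms C4–C3; the ortho phenoxide then O-alkylates the CH(Br)NO2 carbon of 10 (6-exo-tet, O1–C2) to give 11, and E1cB loss of nitrite (C3–H is α to the ketone and benzylic) aromatises the pyranone and destroys both transient stereocentres, while the competing phenoxide oxa-Michael/Henry adduct cannot dehydrate at its quaternary C(Br)NO2 carbon and so reverts; the closest known reactions are the triazolylidene-catalysed intermolecular Stetter reaction of aldehydes with nitroalkenes and the domino Michael/O-alkylation of 1,3-dicarbonyls or naphthols with (Z)-bromonitroalkenes followed by HNO2 elimination (interrupted Feist–Bénary furan synthesis).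

Step 7
Reactants: 12 5,7-bis(benzyloxy)-3-[3-(benzyloxy)-4,5-dimethoxyphenyl]-6-methoxy-4H-chromen-4-one
Product: 13 7-(benzyloxy)-3-[3-(benzyloxy)-4,5-dimethoxyphenyl]-5-hydroxy-6-methoxy-4H-chromen-4-one
Conditions: BCl3 (1.1 equiv), CH2Cl2, −78 °C; then H2O
Reagents that add atoms: none
Why: Chelation-controlled Lewis-acid ether cleavage: boron bound between C4=O and O5 removes only the peri benzyl ether at low temperature, leaving the 7- and 3'-benzyl ethers and all methyl ethers.

Step 8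
Reactants: 13 7-(benzyloxy)-3-[3-(benzyloxy)-4,5-dimethoxyphenyl]-5-hydroxy-6-methoxy-4H-chromen-4-one
Product: 15 7-(benzyloxy)-3-[3-(benzyloxy)-4,5-dimethoxyphenyl]-5,8-dihydroxy-6-methoxy-4H-chromen-4-one, via 8-O-sulfate 14 (not isolated)
Conditions: K2S2O8 (1.2 equiv), aq KOH, pyridine, 10–15 °C, N2; then 2 M H2SO4, 70 °C
Reagents that add atoms: potassium peroxodisulfate, [K+].[K+].[O-]S(=O)(=O)OOS(=O)(=O)[O-]
Why: Elbs persulfate oxidation: the 5-phenoxide reacts through C8, its para position and the only free A-ring carbon, and the B ring has no free phenol; the sulfate ester protects the new hydroquinone until acid hydrolysis.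

Step 9
Reactants: 15 7-(benzyloxy)-3-[3-(benzyloxy)-4,5-dimethoxyphenyl]-5,8-dihydroxy-6-methoxy-4H-chromen-4-one
Product: 16 5,7,8-trihydroxy-3-(3-hydroxy-4,5-dimethoxyphenyl)-6-methoxy-4H-chromen-4-one (5,7,8,3'-tetrahydroxy-6,4',5'-trimethoxyisoflavone)
Conditions: H2 (1 atm), 10% Pd/C, THF/MeOH, rt, work-up under N2
Reagents that add atoms: none
Why: Catalytic hydrogenolysis cleaves both benzyl ethers; at 1 atm and rt the vinylogous-ester C2=C3 bond and the methyl ethers are not reduced.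

## Compound list

1 | 2,4,6-trihydroxybenzaldehyde | O=Cc1c(O)cc(O)cc1O | starting material
2 | 2,4-bis(benzyloxy)-6-hydroxybenzaldehyde | O=Cc1c(O)cc(OCc2ccccc2)cc1OCc1ccccc1 | intermediate
3 | potassium 2,6-bis(benzyloxy)-3-formyl-4-hydroxyphenyl sulfate | O=Cc1c(O)cc(OCc2ccccc2)c(OS(=O)(=O)[O-])c1OCc1ccccc1.[K+] | intermediate (not isolated)
4 | 2,4-bis(benzyloxy)-3,6-dihydroxybenzaldehyde | O=Cc1c(O)cc(OCc2ccccc2)c(O)c1OCc1ccccc1 | intermediate
5 | 2,4-bis(benzyloxy)-6-hydroxy-3-methoxybenzaldehyde | O=Cc1c(O)cc(OCc2ccccc2)c(OC)c1OCc1ccccc1 | intermediate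
6 | 3-hydroxy-4,5-dimethoxybenzaldehyde | O=Cc1cc(O)c(OC)c(OC)c1 | starting material
7 | 3-(benzyloxy)-4,5-dimethoxybenzaldehyde | O=Cc1cc(OC)c(OC)c(OCc2ccccc2)c1 | intermediate
8 | bromonitromethane | BrC[N+](=O)[O-] | starting material
9 | (Z)-1-(benzyloxy)-5-(2-bromo-2-nitroethenyl)-2,3-dimethoxybenzene | O=[N+]([O-])/C(Br)=C/c1cc(OC)c(OC)c(OCc2ccccc2)c1 | intermediate
10 | 1-[2,4-bis(benzyloxy)-6-hydroxy-3-methoxyphenyl]-2-[3-(benzyloxy)-4,5-dimethoxyphenyl]-3-bromo-3-nitropropan-1-one (racemic mixture of diastereomers) | O=C(c1c(O)cc(OCc2ccccc2)c(OC)c1OCc1ccccc1)C(c1cc(OC)c(OC)c(OCc2ccccc2)c1)C(Br)[N+](=O)[O-] | intermediate (not isolated)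
11 | 5,7-bis(benzyloxy)-3-[3-(benzyloxy)-4,5-dimethoxyphenyl]-6-methoxy-2-nitrochroman-4-one (racemic mixture of diastereomers) | O=C1c2c(OCc3ccccc3)c(OC)c(OCc3ccccc3)cc2OC([N+](=O)[O-])C1c1cc(OC)c(OC)c(OCc2ccccc2)c1 | intermediate (not isolated)
12 | 5,7-bis(benzyloxy)-3-[3-(benzyloxy)-4,5-dimethoxyphenyl]-6-methoxy-4H-chromen-4-one | O=c1c(-c2cc(OC)c(OC)c(OCc3ccccc3)c2)coc2cc(OCc3ccccc3)c(OC)c(OCc3ccccc3)c12 | intermediate
13 | 7-(benzyloxy)-3-[3-(benzyloxy)-4,5-dimethoxyphenyl]-5-hydroxy-6-methoxy-4H-chromen-4-one | O=c1c(-c2cc(OC)c(OC)c(OCc3ccccc3)c2)coc2cc(OCc3ccccc3)c(OC)c(O)c12 | intermediate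
14 | potassium 7-(benzyloxy)-3-[3-(benzyloxy)-4,5-dimethoxyphenyl]-5-hydroxy-6-methoxy-4-oxo-4H-chromen-8-yl sulfate | O=c1c(-c2cc(OC)c(OC)c(OCc3ccccc3)c2)coc2c(OS(=O)(=O)[O-])c(OCc3ccccc3)c(OC)c(O)c12.[K+] | intermediate (not isolated)
15 | 7-(benzyloxy)-3-[3-(benzyloxy)-4,5-dimethoxyphenyl]-5,8-dihydroxy-6-methoxy-4H-chromen-4-one | O=c1c(-c2cc(OC)c(OC)c(OCc3ccccc3)c2)coc2c(O)c(OCc3ccccc3)c(OC)c(O)c12 | intermediate
16 | 5,7,8-trihydroxy-3-(3-hydroxy-4,5-dimethoxyphenyl)-6-methoxy-4H-chromen-4-one | COc1cc(-c2coc3c(O)c(O)c(OC)c(O)c3c2=O)cc(O)c1OC | target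

## Step count and risks

Total step count: 9. Longest linear sequence: 7 (steps 1, 2, 3, 6, 7, 8, 9).

Three steps most likely to fail:

**Step 6.** The carbene may be alkylated or oxidised by the bromonitroalkene, and the 2,6-disubstituted, electron-rich aldehyde may form its Breslow intermediate slowly. The fallback sets out from 5 and 7 and comes back at 12. Condense 7 with nitromethane (NH4OAc, AcOH, 100 °C) to the nitrostyrene (E)-1-(benzyloxy)-2,3-dimethoxy-5-(2-nitroethenyl)benzene F1. Run the Stetter addition of 5 to F1 with the same triazolylidene (NaOAc, t-AmOH) to the β-nitro ketone 1-[2,4-bis(benzyloxy)-6-hydroxy-3-methoxyphenyl]-2-[3-(benzyloxy)-4,5-dimethoxyphenyl]-3-nitropropan-1-one F2. K2CO3 in MeCN then eliminates nitrite to the α-aryl enone 1-[2,4-bis(benzyloxy)-6-hydroxy-3-methoxyphenyl]-2-[3-(benzyloxy)-4,5-dimethoxyphenyl]prop-2-en-1-one F3, which closes by 6-endo oxa-Michael addition to the racemic isoflavanone 5,7-bis(benzyloxy)-3-[3-(benzyloxy)-4,5-dimethoxyphenyl]-6-methoxychroman-4-one F4. DDQ in dioxane at reflux dehydrogenates F4 to 12. This removes the bromine-specific failure modes and replaces the redox-neutral domino with a Stetter/elimination/dehydrogenation sequence; it does not remove the hindered-aldehyde risk.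

**Step 8.** The isoflavone ring can open in aqueous alkali, and Elbs yields on chelated 5-hydroxychromones are low. The fallback sets out from 13 and comes back at 15. Oxidise 13 without base using PhI(OCOCF3)2 in MeCN/H2O at 0 °C (para-oxidation of the phenol) to the quinone 7-(benzyloxy)-3-[3-(benzyloxy)-4,5-dimethoxyphenyl]-6-methoxy-4H-chromene-4,5,8-trione F5, then reduce F5 with aqueous Na2S2O4 to the hydroquinone 15.

**Step 2.** The dibenzyl ether is poorly soluble in aqueous alkali and Elbs yields are low. The fallback sets out from 2 and comes back at 4. Oxidise 2 with Fremy's salt (potassium nitrosodisulfonate, KH2PO4 buffer, acetone/H2O; Teuber oxidation) to the formylquinone 2,4-bis(benzyloxy)-3,6-dioxocyclohexa-1,4-diene-1-carbaldehyde F6, then reduce F6 with aqueous Na2S2O4 to 4.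

## Further compounds

F1 | step 6 | (E)-1-(benzyloxy)-2,3-dimethoxy-5-(2-nitroethenyl)benzene | O=[N+]([O-])/C=C/c1cc(OC)c(OC)c(OCc2ccccc2)c1
F2 | step 6 | 1-[2,4-bis(benzyloxy)-6-hydroxy-3-methoxyphenyl]-2-[3-(benzyloxy)-4,5-dimethoxyphenyl]-3-nitropropan-1-one (racemic) | O=C(c1c(O)cc(OCc2ccccc2)c(OC)c1OCc1ccccc1)C(C[N+](=O)[O-])c1cc(OC)c(OC)c(OCc2ccccc2)c1
F3 | step 6 | 1-[2,4-bis(benzyloxy)-6-hydroxy-3-methoxyphenyl]-2-[3-(benzyloxy)-4,5-dimethoxyphenyl]prop-2-en-1-one | C=C(C(=O)c1c(O)cc(OCc2ccccc2)c(OC)c1OCc1ccccc1)c1cc(OC)c(OC)c(OCc2ccccc2)c1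
F4 | step 6 | 5,7-bis(benzyloxy)-3-[3-(benzyloxy)-4,5-dimethoxyphenyl]-6-methoxychroman-4-one (racemic) | O=C1c2c(OCc3ccccc3)c(OC)c(OCc3ccccc3)cc2OCC1c1cc(OC)c(OC)c(OCc2ccccc2)c1
F5 | step 8 | 7-(benzyloxy)-3-[3-(benzyloxy)-4,5-dimethoxyphenyl]-6-methoxy-4H-chromene-4,5,8-trione | O=C1C(OC)=C(OCc2ccccc2)C(=O)C2=C1C(=O)C(c1cc(OC)c(OC)c(OCc3ccccc3)c1)=CO2
F6 | step 2 | 2,4-bis(benzyloxy)-3,6-dioxocyclohexa-1,4-diene-1-carbaldehyde | O=CC1=C(OCc2ccccc2)C(=O)C(OCc2ccccc2)=CC1=O
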